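**Plan**
- Retrosynthetic cuts, in order: indole N–S (tosyl); pyrrole C5–Br back to C5–CO2H; pyrrole C2–C3 and C4–C5 ([3+2] of a glycine imine with a two-carbon acetylene equivalent); the imine C=N; oxazole O1–C5 and C2–N3 (cyclodehydration of a keto-oxamate); the CH2–N bond and the indole C3–acyl bond.
- Enabling feature: the pyrrole has H on C3 and C4 and Br on C5 next to N1. C5 can first carry a carboxyl, so N1–C5 is a glycine ester, pyrrole C2 is the formyl carbon on oxazole C2, and C3–C4 come from (E)-1,2-bis(phenylsulfonyl)ethene.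
- Forward order: the indole is bought and acylated at C3; the oxazole ring closes at step 5; the pyrrole ring is made at step 10; bromine replaces the carboxyl at step 12; the tosyl group leaves last.
- Protecting groups: N-tosyl stays on the indole through the bromination to keep the methoxyindole away from NBS; an allyl ester allows neutral unmasking of the acid without losing the tosyl group.
- Stereochemistry: the target has no stereocentre; the four centres of the cycloadduct are transient, and the E aldimine is the thermodynamic isomer.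

Key step: step 10

Assumption: cycloadduct 16 is drawn as one enantiomer of one racemic diastereomer (2,5-cis, 3,4-trans); which diastereomer forms is immaterial because all four centres are destroyed in the same flask. Ts = p-toluenesulfonyl, allyl = prop-2-en-1-yl.

**Route**

Step 1
Reactants: 1 6-bromo-4-methoxy-1H-indole; 2 chloroacetyl chloride
Product: 3 1-(6-bromo-4-methoxy-1H-indol-3-yl)-2-chloroethan-1-one
Conditions: pyridine, toluene, 60 °C
Reagents that add atoms: none
Why: Friedel–Crafts-type acylation of the NH-indole should go to the enamine-like C3, its most nucleophilic carbon, with pyridine taking up the HCl so that the methyl ether and the aryl bromide are untouched.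

Step 2
Reactants: 3 1-(6-bromo-4-methoxy-1H-indol-3-yl)-2-chloroethan-1-one
Product: 4 2-azido-1-(6-bromo-4-methoxy-1H-indol-3-yl)ethan-1-one
Conditions: NaN3, DMF, rt
Reagents that add atoms: sodium azide, [Na+].[N-]=[N+]=[N-]
Why: SN2 displacement of the α-chloro ketone, a strongly activated primary electrophile, by azide should be clean at room temperature.

Step 3
Reactants: 4 2-azido-1-(6-bromo-4-methoxy-1H-indol-3-yl)ethan-1-one
Product: 6 2-amino-1-(6-bromo-4-methoxy-1H-indol-3-yl)ethan-1-one hydrochloride, via iminophosphorane 5 (not isolated)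
Conditions: PPh3, THF, rt; H2O, 50 °C; then HCl (2 M in Et2O), 0 °C
Reagents that add atoms: hydrogen chloride, Cl
Why: Staudinger reduction gives the iminophosphorane with loss of N2, water hydrolyses it, and immediate salt formation keeps the α-amino ketone from self-condensing, while the aryl bromide, which hydrogenation would endanger, is left alone.

Step 4
Reactants: 6 2-amino-1-(6-bromo-4-methoxy-1H-indol-3-yl)ethan-1-one hydrochloride; 7 ethyl chlorooxoacetate
Product: 8 ethyl 2-{[2-(6-bromo-4-methoxy-1H-indol-3-yl)-2-oxoethyl]amino}-2-oxoacetate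
Conditions: Et3N, THF, 0 °C → rt
Reagents that add atoms: none
Why: N-acylation of the liberated primary amine by the acid chloride (amide formation) is far faster than any reaction at the ethyl ester or at the weakly nucleophilic indole N–H.

Step 5
Reactants: 8 ethyl 2-{[2-(6-bromo-4-methoxy-1H-indol-3-yl)-2-oxoethyl]amino}-2-oxoacetate
Product: 9 ethyl 5-(6-bromo-4-methoxy-1H-indol-3-yl)oxazole-2-carboxylate
Conditions: POCl3, toluene, 90 °C
Reagents that add atoms: none
Why: Robinson–Gabriel cyclodehydration, in which POCl3 activates the keto-amide, the amide oxygen closes on the ketone carbon (5-exo-trig) and loss of water gives the aromatic oxazole, as known for 5-(indol-3-yl)oxazoles and 5-aryloxazole-2-carboxylates.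

Step 6
Reactants: 9 ethyl 5-(6-bromo-4-methoxy-1H-indol-3-yl)oxazole-2-carboxylate
Product: 10 ethyl 5-(6-bromo-4-methoxy-1-tosyl-1H-indol-3-yl)oxazole-2-carboxylate
Conditions: NaH, TsCl, THF/DMF, 0 °C → rt
Reagents that add atoms: p-toluenesulfonyl chloride, Cc1ccc(S(=O)(=O)Cl)cc1
Why: N-sulfonylation of the sodium indolide should be selective because the indole N–H is the only acidic site and the ester is inert to NaH at 0 °C.

Step 7
Reactants: 10 ethyl 5-(6-bromo-4-methoxy-1-tosyl-1H-indol-3-yl)oxazole-2-carboxylate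
Product: 11 [5-(6-bromo-4-methoxy-1-tosyl-1H-indol-3-yl)oxazol-2-yl]methanol
Conditions: NaBH4, EtOH/THF, 0 °C → rt
Reagents that add atoms: none
Why: The ester on the electron-poor oxazole C2 is activated like other azole-2-carboxylates and should undergo hydride reduction with NaBH4 to the primary alcohol, the sulfonamide and the aryl bromide being inert.

Step 8
Reactants: 11 [5-(6-bromo-4-methoxy-1-tosyl-1H-indol-3-yl)oxazol-2-yl]methanol
Product: 12 5-(6-bromo-4-methoxy-1-tosyl-1H-indol-3-yl)oxazole-2-carbaldehyde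
Conditions: MnO2 (activated), CH2Cl2, rt
Reagents that add atoms: none
Why: MnO2 oxidation of a heteroaryl (benzylic-type) carbinol stops at the aldehyde and does not touch the protected indole.

Step 9
Reactants: 12 5-(6-bromo-4-methoxy-1-tosyl-1H-indol-3-yl)oxazole-2-carbaldehyde; 13 glycine allyl ester p-toluenesulfonate
Product: 14 allyl (E)-N-{[5-(6-bromo-4-methoxy-1-tosyl-1H-indol-3-yl)oxazol-2-yl]methylidene}glycinate
Conditions: Et3N, MgSO4, CH2Cl2, rt
Reagents that add atoms: none
Why: Imine condensation of the electrophilic heteroaryl aldehyde with the free-based glycine ester, with MgSO4 taking up the water, should give the conjugated aldimine in its thermodynamic E geometry.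

Step 10
Reactants: 14 allyl (E)-N-{[5-(6-bromo-4-methoxy-1-tosyl-1H-indol-3-yl)oxazol-2-yl]methylidene}glycinate; 15 (E)-1,2-bis(phenylsulfonyl)ethene
Product: 17 allyl 5-[5-(6-bromo-4-methoxy-1-tosyl-1H-indol-3-yl)oxazol-2-yl]-1H-pyrrole-2-carboxylate, via bis-sulfonyl pyrrolidine 16 (not isolated)
Conditions: AgOAc (10 mol%), PPh3 (10 mol%), Et3N (20 mol%), toluene, rt; then DBU (3 equiv), rt
Reagents that add atoms: none
Why: AgOAc and Et3N convert imine 14 into an N-metalated azomethine ylide of monovalent silver, held W-shaped by N,O-chelation, and this dipole adds across the electron-poor alkene 15 in a [3+2] cycloaddition that forms pyrrole C2–C3 and C4–C5 together. The closest known reaction type is the metal-catalysed azomethine ylide cycloaddition with 1,2-bis(sulfonyl)ethenes as acetylene equivalents, followed by base-induced aromatisation to 5-aryl-pyrrole-2-carboxylates. The five-membered ring is closed by the cycloaddition itself, the dipole giving C–N–C and the alkene the other two carbons; should the process be stepwise, Michael addition is followed by a 5-endo-trig Mannich closure on the metal-bound imine. The four stereocentres of 16 are set by the ylide geometry (2,5-cis) and the E alkene (3,4-trans), but none survives: DBU removes the acidic C–H next to the ester, the neighbouring sulfinate leaves by E1cB, and a second, vinylogous sulfinate loss with tautomerisation gives the pyrrole without an oxidant. No regiocontrol is needed because 15 is symmetrical; the step needs elimination to outrun retro-Mannich opening, which the two sulfinate leaving groups and the gain of aromaticity secure. The ester that stabilises the ylide ends on the carbon that will carry bromine.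

Step 11
Reactants: 17 allyl 5-[5-(6-bromo-4-methoxy-1-tosyl-1H-indol-3-yl)oxazol-2-yl]-1H-pyrrole-2-carboxylate
Product: 18 5-[5-(6-bromo-4-methoxy-1-tosyl-1H-indol-3-yl)oxazol-2-yl]-1H-pyrrole-2-carboxylic acid
Conditions: Pd(PPh3)4 (5 mol%), morpholine, THF, rt; aq. citric acid work-up
Reagents that add atoms: none
Why: Tsuji–Trost deallylation, in which zerovalent palladium ionises the allyl ester to a π-allyl complex that morpholine captures, is neutral enough to keep the N-tosyl group and runs at a temperature at which oxidative addition into the aryl bromide is slow.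

Step 12
Reactants: 18 5-[5-(6-bromo-4-methoxy-1-tosyl-1H-indol-3-yl)oxazol-2-yl]-1H-pyrrole-2-carboxylic acid
Product: 19 6-bromo-3-[2-(5-bromo-1H-pyrrol-2-yl)oxazol-5-yl]-4-methoxy-1-tosyl-1H-indole
Conditions: NBS (1.05 equiv), NaHCO3, DMF, 0 °C, dark
Reagents that add atoms: N-bromosuccinimide, O=C1CCC(=O)N1Br
Why: Ipso-bromodecarboxylation (Hunsdiecker-type halodecarboxylation of a pyrrole-2-carboxylate): the electrophilic bromine attacks the α-carbon that bears the carboxylate, CO2 leaves from the σ-complex, and the tosyl group holds the methoxyindole back from NBS.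

Step 13
Reactants: 19 6-bromo-3-[2-(5-bromo-1H-pyrrol-2-yl)oxazol-5-yl]-4-methoxy-1-tosyl-1H-indole
Product: 20 6-bromo-3-[2-(5-bromo-1H-pyrrol-2-yl)oxazol-5-yl]-4-methoxy-1H-indole
Conditions: LiOH·H2O, THF/H2O, 60 °C
Reagents that add atoms: none
Why: Hydroxide attacks sulfur of the N-sulfonylindole (sulfonamide cleavage with indolide as leaving group), while the bromopyrrole, present as its pyrrolide, is shielded from nucleophilic substitution.

**Compound list**
1 | 6-bromo-4-methoxy-1H-indole | COc1cc(Br)cc2[nH]ccc12 | starting material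
2 | chloroacetyl chloride | O=C(Cl)CCl | starting material
3 | 1-(6-bromo-4-methoxy-1H-indol-3-yl)-2-chloroethan-1-one | COc1cc(Br)cc2[nH]cc(C(=O)CCl)c12 | intermediate
4 | 2-azido-1-(6-bromo-4-methoxy-1H-indol-3-yl)ethan-1-one | COc1cc(Br)cc2[nH]cc(C(=O)CN=[N+]=[N-])c12 | intermediate
5 | 1-(6-bromo-4-methoxy-1H-indol-3-yl)-2-[(triphenylphosphoranylidene)amino]ethan-1-one | COc1cc(Br)cc2[nH]cc(C(=O)CN=P(c3ccccc3)(c3ccccc3)c3ccccc3)c12 | intermediate (not isolated)
6 | 2-amino-1-(6-bromo-4-methoxy-1H-indol-3-yl)ethan-1-one hydrochloride | COc1cc(Br)cc2[nH]cc(C(=O)CN)c12.Cl | intermediate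
7 | ethyl chlorooxoacetate | CCOC(=O)C(=O)Cl | starting material
8 | ethyl 2-{[2-(6-bromo-4-methoxy-1H-indol-3-yl)-2-oxoethyl]amino}-2-oxoacetate | CCOC(=O)C(=O)NCC(=O)c1c[nH]c2cc(Br)cc(OC)c12 | intermediate
9 | ethyl 5-(6-bromo-4-methoxy-1H-indol-3-yl)oxazole-2-carboxylate | CCOC(=O)c1ncc(-c2c[nH]c3cc(Br)cc(OC)c23)o1 | intermediate
10 | ethyl 5-(6-bromo-4-methoxy-1-tosyl-1H-indol-3-yl)oxazole-2-carboxylate | CCOC(=O)c1ncc(-c2cn(S(=O)(=O)c3ccc(C)cc3)c3cc(Br)cc(OC)c23)o1 | intermediate
11 | [5-(6-bromo-4-methoxy-1-tosyl-1H-indol-3-yl)oxazol-2-yl]methanol | OCc1ncc(-c2cn(S(=O)(=O)c3ccc(C)cc3)c3cc(Br)cc(OC)c23)o1 | intermediate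
12 | 5-(6-bromo-4-methoxy-1-tosyl-1H-indol-3-yl)oxazole-2-carbaldehyde | O=Cc1ncc(-c2cn(S(=O)(=O)c3ccc(C)cc3)c3cc(Br)cc(OC)c23)o1 | intermediate
13 | glycine allyl ester p-toluenesulfonate | C=CCOC(=O)CN.Cc1ccc(S(=O)(=O)O)cc1 | starting material
14 | allyl (E)-N-{[5-(6-bromo-4-methoxy-1-tosyl-1H-indol-3-yl)oxazol-2-yl]methylidene}glycinate | C=CCOC(=O)C/N=C/c1ncc(-c2cn(S(=O)(=O)c3ccc(C)cc3)c3cc(Br)cc(OC)c23)o1 | intermediate (key-step precursor)
15 | (E)-1,2-bis(phenylsulfonyl)ethene | O=S(=O)(/C=C/S(=O)(=O)c1ccccc1)c1ccccc1 | starting material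
16 | allyl (2,5-cis,3,4-trans)-5-[5-(6-bromo-4-methoxy-1-tosyl-1H-indol-3-yl)oxazol-2-yl]-3,4-bis(phenylsulfonyl)pyrrolidine-2-carboxylate, racemic | N1[C@@H](C(=O)OCC=C)[C@H](S(=O)(=O)c2ccccc2)[C@@H](S(=O)(=O)c2ccccc2)[C@H]1c1ncc(-c2cn(S(=O)(=O)c3ccc(C)cc3)c3cc(Br)cc(OC)c23)o1 | intermediate (not isolated)
17 | allyl 5-[5-(6-bromo-4-methoxy-1-tosyl-1H-indol-3-yl)oxazol-2-yl]-1H-pyrrole-2-carboxylate | C=CCOC(=O)c1ccc(-c2ncc(-c3cn(S(=O)(=O)c4ccc(C)cc4)c4cc(Br)cc(OC)c34)o2)[nH]1 | intermediate (key-step product)
18 | 5-[5-(6-bromo-4-methoxy-1-tosyl-1H-indol-3-yl)oxazol-2-yl]-1H-pyrrole-2-carboxylic acid | O=C(O)c1ccc(-c2ncc(-c3cn(S(=O)(=O)c4ccc(C)cc4)c4cc(Br)cc(OC)c34)o2)[nH]1 | intermediate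
19 | 6-bromo-3-[2-(5-bromo-1H-pyrrol-2-yl)oxazol-5-yl]-4-methoxy-1-tosyl-1H-indole | Brc1ccc(-c2ncc(-c3cn(S(=O)(=O)c4ccc(C)cc4)c4cc(Br)cc(OC)c34)o2)[nH]1 | intermediate
20 | 6-bromo-3-[2-(5-bromo-1H-pyrrol-2-yl)oxazol-5-yl]-4-methoxy-1H-indole | COc1cc(Br)cc2[nH]cc(-c3cnc(-c4ccc(Br)[nH]4)o3)c12 | target

**Count**
Total steps: 13. Longest linear sequence: 13 steps (1 → 20); compounds 2, 7, 13 and 15 are bought.

**Steps most likely to fail**

1. Step 12. The electrophilic bromination may stray from ipso attack to a pyrrole β-carbon or to oxazole C4, or run on to a dibromide. The fallback sets out from 18 and separates the two events. Protodecarboxylation with Ag2CO3 (10 mol%) and AcOH in DMSO at 120 °C should give the α-unsubstituted pyrrole 6-bromo-4-methoxy-3-[2-(1H-pyrrol-2-yl)oxazol-5-yl]-1-tosyl-1H-indole F1. C–H bromination of this compound with NBS in THF at −78 °C, which for a 2-substituted pyrrole goes to the free α-carbon, comes back to the route at 19.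

2. Step 10. The electron-poor aldimine may hydrolyse or oligomerise before the ylide forms, or the sequence may stall after conjugate addition or after the first sulfinate loss. The fallback sets out from 12 and builds the same pyrrole by a nitrene-type ring closure:
   - Wittig homologation with (triphenylphosphoranylidene)acetaldehyde in toluene at 80 °C should give the enal (E)-3-[5-(6-bromo-4-methoxy-1-tosyl-1H-indol-3-yl)oxazol-2-yl]prop-2-enal F2.
   - Knoevenagel-type condensation with methyl azidoacetate (NaOMe, MeOH, −15 °C) should give the dienyl azide methyl (2Z,4E)-2-azido-5-[5-(6-bromo-4-methoxy-1-tosyl-1H-indol-3-yl)oxazol-2-yl]penta-2,4-dienoate F3.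
   - Loss of N2 and ring closure under ZnI2 catalysis in CH2Cl2 at rt (Hemetsberger-type cyclisation of a dienyl azide) should give methyl 5-[5-(6-bromo-4-methoxy-1-tosyl-1H-indol-3-yl)oxazol-2-yl]-1H-pyrrole-2-carboxylate F4.
   - Neutral ester cleavage with Me3SnOH in 1,2-dichloroethane at 80 °C keeps the tosyl group and comes back to the route at 18.

3. Step 5. Ring closure may be slow because the 3-acylindole carbonyl is a deactivated vinylogous amide crowded by the peri methoxy group, so the material may degrade in hot POCl3. The fallback sets out from azide 4 and replaces steps 3 to 5 by a tandem Staudinger/aza-Wittig oxazole synthesis. PPh3 in toluene gives iminophosphorane 5. Acylation with 7 in the presence of Et3N should give the imidoyl chloride ethyl (Z)-2-chloro-2-{[2-(6-bromo-4-methoxy-1H-indol-3-yl)-2-oxoethyl]imino}acetate F5, which is not isolated. It closes through the enol oxygen with loss of HCl and comes back to the route at 9.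

**Further compounds**
F1 | step 12 | 6-bromo-4-methoxy-3-[2-(1H-pyrrol-2-yl)oxazol-5-yl]-1-tosyl-1H-indole | c1cc(-c2ncc(-c3cn(S(=O)(=O)c4ccc(C)cc4)c4cc(Br)cc(OC)c34)o2)[nH]c1
F2 | step 10 | (E)-3-[5-(6-bromo-4-methoxy-1-tosyl-1H-indol-3-yl)oxazol-2-yl]prop-2-enal | O=C/C=C/c1ncc(-c2cn(S(=O)(=O)c3ccc(C)cc3)c3cc(Br)cc(OC)c23)o1
F3 | step 10 | methyl (2Z,4E)-2-azido-5-[5-(6-bromo-4-methoxy-1-tosyl-1H-indol-3-yl)oxazol-2-yl]penta-2,4-dienoate | COC(=O)/C(N=[N+]=[N-])=C/C=C/c1ncc(-c2cn(S(=O)(=O)c3ccc(C)cc3)c3cc(Br)cc(OC)c23)o1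
F4 | step 10 | methyl 5-[5-(6-bromo-4-methoxy-1-tosyl-1H-indol-3-yl)oxazol-2-yl]-1H-pyrrole-2-carboxylate | COC(=O)c1ccc(-c2ncc(-c3cn(S(=O)(=O)c4ccc(C)cc4)c4cc(Br)cc(OC)c34)o2)[nH]1
F5 | step 5 | ethyl (Z)-2-chloro-2-{[2-(6-bromo-4-methoxy-1H-indol-3-yl)-2-oxoethyl]imino}acetate | CCOC(=O)/C(Cl)=N/CC(=O)c1c[nH]c2cc(Br)cc(OC)c12
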